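Ring A is cut at three bonds, C4a–C8a, C5–C6 and C7–C8, because its oxygen-bearing carbons C6 and C7 are neighbours flanked by C5–H and C8–H and ring A is fused to ring B at C4a–C8a. A ruthenium-catalysed [2+2+2] cyclotrimerisation of an enediyne with bis(pinacolatoboryl)acetylene therefore closes rings A and B in one operation and delivers C6 and C7 as C–B bonds, which are oxidised to the catechol. The precursor is an open-chain (E)-enediyne with terminal alkynes on C1 and C4 that already holds both stereocentres (C1, C2), the tert-butyl ester at C2, the acetonide-protected aryl group and the di-tert-butyl L-malate ester at C3.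

Key step: step 11

Remark: lignan numbering is used (C1 aryl-bearing, C2 carboxyl-bearing, C3 ester-bearing, C4 vinylic CH, ring A = C4a, C5–C8, C8a), Ar = 2,2-dimethyl-1,3-benzodioxol-5-yl, and the CIP label at C1 or C2 changes when a neighbour changes priority although the spatial arrangement stays the same once each centre is set.

Step 1
Reactants: 1 3,4-dihydroxybenzaldehyde
Product: 2 2,2-dimethyl-1,3-benzodioxole-5-carbaldehyde
Conditions: 2,2-dimethoxypropane, TsOH·H2O (cat.), benzene, reflux, Soxhlet with 4 Å MS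
Reagents that add atoms: 2,2-dimethoxypropane, COC(C)(C)OC
Why: Acid-catalysed ketal exchange (acetonide formation) ties both phenols into a benzodioxole that withstands bases, enolates and zerovalent palladium and is removed by aqueous TFA in the last step.

Step 2
Reactants: 2 2,2-dimethyl-1,3-benzodioxole-5-carbaldehyde; 3 Meldrum's acid (2,2-dimethyl-1,3-dioxane-4,6-dione)
Product: 4 5-(Ar-methylidene)-2,2-dimethyl-1,3-dioxane-4,6-dione
Conditions: pyrrolidine (cat.), AcOH (cat.), benzene, rt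
Reagents that add atoms: none
Why: Knoevenagel condensation of the non-enolisable aldehyde with the acidic methylene of Meldrum's acid should give the doubly activated arylidene acceptor that the next step needs.

Step 3
Reactants: 4 5-(Ar-methylidene)-2,2-dimethyl-1,3-dioxane-4,6-dione; 5 ethynyltrimethylsilane
Product: 6 5-[(1R)-1-Ar-3-(trimethylsilyl)prop-2-yn-1-yl]-2,2-dimethyl-1,3-dioxane-4,6-dione
Conditions: Cu(OAc)2·H2O (10 mol %), sodium L-ascorbate (20 mol %), PINAP-type chiral P,N ligand (10 mol %, the enantiomer that gives the R adduct), 5 (excess), H2O/t-BuOH, 0 °C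
Reagents that add atoms: none
Why: Catalytic enantioselective conjugate alkynylation: ascorbate reduces the copper salt to monovalent copper, whose acetylide bound to the chiral P,N ligand adds 1,4 to one face of the arylidene Meldrum's acid and so sets C1, while the silyl group keeps the alkyne masked for the base steps that follow.

Step 4
Reactants: 6 5-[(1R)-1-Ar-3-(trimethylsilyl)prop-2-yn-1-yl]-2,2-dimethyl-1,3-dioxane-4,6-dione
Product: 8 tert-butyl (3R)-3-Ar-5-(trimethylsilyl)pent-4-ynoate, via malonic half ester 7 (not isolated)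
Conditions: t-BuOH, toluene, 100 °C; then Cu2O (cat.), MeCN, 80 °C
Reagents that add atoms: tert-butanol, CC(C)(C)O
Why: Alcoholysis of the Meldrum's acid ring by tert-butanol expels acetone and leaves the malonic half ester, whose Cu2O-catalysed decarboxylation gives the tert-butyl ester, and C1 carries no acidic hydrogen here so its configuration is kept.

Step 5
Reactants: 8 tert-butyl (3R)-3-Ar-5-(trimethylsilyl)pent-4-ynoate; 9 prop-2-en-1-yl bromoacetate (allyl bromoacetate)
Product: 11 1-tert-butyl 4-prop-2-en-1-yl (2R)-2-[(1R)-1-Ar-3-(trimethylsilyl)prop-2-yn-1-yl]butanedioate, via lithium enolate 10 (not isolated)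
Conditions: LiN(iPr)2, THF, −78 °C; then 9, −78 to −40 °C
Reagents that add atoms: none
Why: SN2 alkylation of the ester enolate under 1,2-induction: with C1–H eclipsing the enolate double bond to avoid allylic strain, the aryl group stands anti to the incoming bromoacetate and the slim silylethynyl group to the side, so C2 should form mainly with the relative configuration that becomes 1,2-trans in ring B (a carbon electrophile is used for this centre because a proton would enter the same face and give the cis series), the minor epimer being removed by chromatography.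

Step 6
Reactants: 11 1-tert-butyl 4-prop-2-en-1-yl (2R)-2-[(1R)-1-Ar-3-(trimethylsilyl)prop-2-yn-1-yl]butanedioate; 12 3-(trimethylsilyl)prop-2-ynal
Product: 16 1-tert-butyl 4-prop-2-en-1-yl (2S,3E)-2-[(1R)-1-Ar-3-(trimethylsilyl)prop-2-yn-1-yl]-3-[3-(trimethylsilyl)prop-2-yn-1-ylidene]butanedioate, via lithium enolate 13 (not isolated), via lithium aldolate 14 (not isolated), via acetate 15 (not isolated)
Conditions: LiN(iPr)2, THF, −78 °C; 12, −78 °C; Ac2O, −78 to 0 °C; DBU, 0 °C to rt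
Reagents that add atoms: none
Why: Aldol condensation: LiN(iPr)2 removes a proton from the unhindered methylene next to the allyl ester faster than from the hindered methine next to the tert-butyl ester, the enolate adds to the ynal, and acetylation followed by DBU-induced E1cB elimination should give mainly the E enyne (alkyne trans to the ester and so cis to C2), the geometry that ring B needs, while C1 and C2 are not touched.

Step 7
Reactants: 16 1-tert-butyl 4-prop-2-en-1-yl (2S,3E)-2-[(1R)-1-Ar-3-(trimethylsilyl)prop-2-yn-1-yl]-3-[3-(trimethylsilyl)prop-2-yn-1-ylidene]butanedioate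
Product: 17 (2E,3S)-4-tert-butoxy-3-[(1R)-1-Ar-3-(trimethylsilyl)prop-2-yn-1-yl]-4-oxo-2-[3-(trimethylsilyl)prop-2-yn-1-ylidene]butanoic acid
Conditions: Pd(PPh3)4 (5 mol %), morpholine, THF, rt
Reagents that add atoms: none
Why: Tsuji–Trost allyl transfer: zerovalent palladium ionises the allyl ester to a π-allyl complex that morpholine captures, which frees the C3 acid under neutral conditions that leave the tert-butyl ester, the C–Si bonds, the alkene geometry and C2 alone.

Step 8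
Reactants: 18 L-malic acid
Product: 19 di-tert-butyl (2S)-2-hydroxybutanedioate
Conditions: tert-butyl 2,2,2-trichloroacetimidate, THF/cyclohexane, rt
Reagents that add atoms: tert-butyl 2,2,2-trichloroacetimidate, CC(C)(C)OC(=N)C(Cl)(Cl)Cl
Why: Imidate esterification: each carboxylic acid protonates the imidate and is tert-butylated, whereas the secondary alcohol needs a Lewis acid to react and stays free, and the stereocentre is not involved.

Step 9
Reactants: 17 (2E,3S)-4-tert-butoxy-3-[(1R)-1-Ar-3-(trimethylsilyl)prop-2-yn-1-yl]-4-oxo-2-[3-(trimethylsilyl)prop-2-yn-1-ylidene]butanoic acid; 19 di-tert-butyl (2S)-2-hydroxybutanedioate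
Product: 20 1-tert-butyl 4-[(2S)-1,4-di-tert-butoxy-1,4-dioxobutan-2-yl] (2S,3E)-2-[(1R)-1-Ar-3-(trimethylsilyl)prop-2-yn-1-yl]-3-[3-(trimethylsilyl)prop-2-yn-1-ylidene]butanedioate
Conditions: DIC, DMAP (cat.), CH2Cl2, 0 °C to rt
Reagents that add atoms: none
Why: Steglich esterification through the O-acylisourea and the acylpyridinium ion acylates the malate hydroxyl with retention at the malate carbon; the malate is attached only now because its acyloxy group would be eliminated by the strong bases of steps 5 and 6, and DMAP is too weak a base to do that or to enolise C2.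

Step 10
Reactants: 20 1-tert-butyl 4-[(2S)-1,4-di-tert-butoxy-1,4-dioxobutan-2-yl] (2S,3E)-2-[(1R)-1-Ar-3-(trimethylsilyl)prop-2-yn-1-yl]-3-[3-(trimethylsilyl)prop-2-yn-1-ylidene]butanedioate
Product: 21 1-tert-butyl 4-[(2S)-1,4-di-tert-butoxy-1,4-dioxobutan-2-yl] (2S,3E)-2-[(1S)-1-Ar-prop-2-yn-1-yl]-3-(prop-2-yn-1-ylidene)butanedioate
Conditions: AgNO3 (20 mol %), acetone/H2O/CH2Cl2, rt
Reagents that add atoms: none
Why: Silver-catalysed protodesilylation cleaves both alkynyl C–Si bonds through silver acetylides that water protonates, under neutral conditions that spare the esters, the acetonide, C2 and the base-sensitive acyloxy succinate.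

Step 11
Reactants: 21 1-tert-butyl 4-[(2S)-1,4-di-tert-butoxy-1,4-dioxobutan-2-yl] (2S,3E)-2-[(1S)-1-Ar-prop-2-yn-1-yl]-3-(prop-2-yn-1-ylidene)butanedioate; 22 bis(pinacolatoboryl)acetylene (2,2'-(ethyne-1,2-diyl)bis(4,4,5,5-tetramethyl-1,3,2-dioxaborolane))
Product: 23 di-tert-butyl (2S)-2-{[(1R,2S)-2-(tert-butoxycarbonyl)-1-Ar-6,7-bis(4,4,5,5-tetramethyl-1,3,2-dioxaborolan-2-yl)-1,2-dihydronaphthalene-3-carbonyl]oxy}butanedioate
Conditions: Cp*RuCl(cod) (10 mol %), 22 (3 equiv), ClCH2CH2Cl, rt, slow addition of 21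
Reagents that add atoms: none
Why: The Cp*RuCl fragment (divalent ruthenium) binds both terminal alkynes of 21 and couples them oxidatively to a ruthenacyclopentadiene, which takes up 22 and releases the arene by reductive elimination, so that C4a–C8a, C5–C6 and C7–C8 form in one catalytic cycle. The closest known reaction type is the Cp*RuCl(cod)-catalysed [2+2+2] cyclotrimerisation of tethered diynes with alkynylboronates, and diborylethyne is an established partner in such cocyclisations. Ring B closes in the oxidative cyclisation (a six-membered carbocycle through the new C4a–C8a bond of the 1,7-diyne), and ring A closes by insertion of the third alkyne followed by reductive elimination (formal [2+2+2] benzannulation). No stereocentre is made, and because the medium is neutral and aprotic C1 and C2 cannot epimerise and the acyloxy succinate cannot eliminate. The step needs cross-selectivity over self-coupling of 21: the tether makes the first coupling intramolecular, the E alkene holds the C4 ethynyl group cis to C2 and so pre-folds ring B, 22 is too hindered to trimerise by itself and is used in excess, and 21 is added slowly. Because 22 is symmetrical, no regiochemistry arises.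

Step 12
Reactants: 23 di-tert-butyl (2S)-2-{[(1R,2S)-2-(tert-butoxycarbonyl)-1-Ar-6,7-bis(4,4,5,5-tetramethyl-1,3,2-dioxaborolan-2-yl)-1,2-dihydronaphthalene-3-carbonyl]oxy}butanedioate
Product: 24 di-tert-butyl (2S)-2-{[(1R,2S)-2-(tert-butoxycarbonyl)-1-Ar-6,7-dihydroxy-1,2-dihydronaphthalene-3-carbonyl]oxy}butanedioate
Conditions: NaBO3·4H2O, THF/H2O, 0 °C to rt, under argon
Reagents that add atoms: sodium perborate tetrahydrate (NaBO3·4H2O), [Na+].[Na+].O[B-]1(O)OO[B-](O)(O)OO1
Why: Boronate oxidation: perborate adds to each boron, the aryl group shifts from boron to oxygen, and hydrolysis of the borate esters should give the ring A catechol under mild conditions that leave the esters, the conjugated alkene and the stereocentres unchanged.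

Step 13
Reactants: 24 di-tert-butyl (2S)-2-{[(1R,2S)-2-(tert-butoxycarbonyl)-1-Ar-6,7-dihydroxy-1,2-dihydronaphthalene-3-carbonyl]oxy}butanedioate
Product: 25 (2S)-2-{[(1R,2S)-2-carboxy-1-(3,4-dihydroxyphenyl)-6,7-dihydroxy-1,2-dihydronaphthalene-3-carbonyl]oxy}butanedioic acid (CNP0323723.1)
Conditions: TFA/H2O (9:1), 0 °C to rt
Reagents that add atoms: none
Why: Acidolysis of the three tert-butyl esters and acid hydrolysis of the acetonide, with water trapping the tert-butyl cation, should free all acids and the second catechol without base, so C1, C2 and the malate centre keep their configuration.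

Compound list
1 | 3,4-dihydroxybenzaldehyde | O=Cc1ccc(O)c(O)c1 | starting material
2 | 2,2-dimethyl-1,3-benzodioxole-5-carbaldehyde | O=Cc1ccc2OC(C)(C)Oc2c1 | intermediate
3 | Meldrum's acid (2,2-dimethyl-1,3-dioxane-4,6-dione) | CC1(C)OC(=O)CC(=O)O1 | starting material
4 | 5-[(2,2-dimethyl-1,3-benzodioxol-5-yl)methylidene]-2,2-dimethyl-1,3-dioxane-4,6-dione | CC1(C)OC(=O)C(=Cc2ccc3OC(C)(C)Oc3c2)C(=O)O1 | intermediate
5 | ethynyltrimethylsilane | C[Si](C)(C)C#C | starting material
6 | 5-[(1R)-1-(2,2-dimethyl-1,3-benzodioxol-5-yl)-3-(trimethylsilyl)prop-2-yn-1-yl]-2,2-dimethyl-1,3-dioxane-4,6-dione | C[Si](C)(C)C#C[C@@H](c1ccc2OC(C)(C)Oc2c1)C1C(=O)OC(C)(C)OC1=O | intermediate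
7 | 3-tert-butoxy-2-[(1R)-1-(2,2-dimethyl-1,3-benzodioxol-5-yl)-3-(trimethylsilyl)prop-2-yn-1-yl]-3-oxopropanoic acid (both epimers at the malonate carbon; not isolated) | C[Si](C)(C)C#C[C@@H](c1ccc2OC(C)(C)Oc2c1)C(C(=O)O)C(=O)OC(C)(C)C | intermediate
8 | tert-butyl (3R)-3-(2,2-dimethyl-1,3-benzodioxol-5-yl)-5-(trimethylsilyl)pent-4-ynoate | C[Si](C)(C)C#C[C@@H](c1ccc2OC(C)(C)Oc2c1)CC(=O)OC(C)(C)C | intermediate
9 | prop-2-en-1-yl bromoacetate | C=CCOC(=O)CBr | starting material
10 | lithium enolate of 8 (C1 as in 8; not isolated) | C[Si](C)(C)C#C[C@@H](c1ccc2OC(C)(C)Oc2c1)C=C(O[Li])OC(C)(C)C | intermediate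
11 | 1-tert-butyl 4-prop-2-en-1-yl (2R)-2-[(1R)-1-(2,2-dimethyl-1,3-benzodioxol-5-yl)-3-(trimethylsilyl)prop-2-yn-1-yl]butanedioate | C[Si](C)(C)C#C[C@@H](c1ccc2OC(C)(C)Oc2c1)[C@H](C(=O)OC(C)(C)C)CC(=O)OCC=C | intermediate
12 | 3-(trimethylsilyl)prop-2-ynal | C[Si](C)(C)C#CC=O | starting material
13 | lithium enolate of 11 at C3, on the allyl ester side (C1 and C2 as in 11; not isolated) | C[Si](C)(C)C#C[C@@H](c1ccc2OC(C)(C)Oc2c1)[C@H](C(=O)OC(C)(C)C)C=C(O[Li])OCC=C | intermediate
14 | lithium aldolate from 13 and 12 (mixture at the two new centres C3 and C4; not isolated) | C[Si](C)(C)C#C[C@@H](c1ccc2OC(C)(C)Oc2c1)[C@H](C(=O)OC(C)(C)C)C(C(=O)OCC=C)C(O[Li])C#C[Si](C)(C)C | intermediate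
15 | acetate of the aldol adduct (mixture at C3 and C4; not isolated) | C[Si](C)(C)C#C[C@@H](c1ccc2OC(C)(C)Oc2c1)[C@H](C(=O)OC(C)(C)C)C(C(=O)OCC=C)C(OC(C)=O)C#C[Si](C)(C)C | intermediate
16 | 1-tert-butyl 4-prop-2-en-1-yl (2S,3E)-2-[(1R)-1-(2,2-dimethyl-1,3-benzodioxol-5-yl)-3-(trimethylsilyl)prop-2-yn-1-yl]-3-[3-(trimethylsilyl)prop-2-yn-1-ylidene]butanedioate | C[Si](C)(C)C#C[C@@H](c1ccc2OC(C)(C)Oc2c1)[C@H](C(=O)OC(C)(C)C)/C(C(=O)OCC=C)=C\C#C[Si](C)(C)C | intermediate
17 | (2E,3S)-4-tert-butoxy-3-[(1R)-1-(2,2-dimethyl-1,3-benzodioxol-5-yl)-3-(trimethylsilyl)prop-2-yn-1-yl]-4-oxo-2-[3-(trimethylsilyl)prop-2-yn-1-ylidene]butanoic acid | C[Si](C)(C)C#C[C@@H](c1ccc2OC(C)(C)Oc2c1)[C@H](C(=O)OC(C)(C)C)/C(C(=O)O)=C\C#C[Si](C)(C)C | intermediate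
18 | L-malic acid ((2S)-2-hydroxybutanedioic acid) | O[C@@H](CC(=O)O)C(=O)O | starting material
19 | di-tert-butyl (2S)-2-hydroxybutanedioate | CC(C)(C)OC(=O)C[C@H](O)C(=O)OC(C)(C)C | intermediate
20 | 1-tert-butyl 4-[(2S)-1,4-di-tert-butoxy-1,4-dioxobutan-2-yl] (2S,3E)-2-[(1R)-1-(2,2-dimethyl-1,3-benzodioxol-5-yl)-3-(trimethylsilyl)prop-2-yn-1-yl]-3-[3-(trimethylsilyl)prop-2-yn-1-ylidene]butanedioate | C[Si](C)(C)C#C[C@@H](c1ccc2OC(C)(C)Oc2c1)[C@H](C(=O)OC(C)(C)C)/C(C(=O)O[C@@H](CC(=O)OC(C)(C)C)C(=O)OC(C)(C)C)=C\C#C[Si](C)(C)C | intermediate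
21 | 1-tert-butyl 4-[(2S)-1,4-di-tert-butoxy-1,4-dioxobutan-2-yl] (2S,3E)-2-[(1S)-1-(2,2-dimethyl-1,3-benzodioxol-5-yl)prop-2-yn-1-yl]-3-(prop-2-yn-1-ylidene)butanedioate (key-step precursor) | C#C[C@@H](c1ccc2OC(C)(C)Oc2c1)[C@H](C(=O)OC(C)(C)C)/C(C(=O)O[C@@H](CC(=O)OC(C)(C)C)C(=O)OC(C)(C)C)=C\C#C | intermediate
22 | bis(pinacolatoboryl)acetylene | CC1(C)OB(C#CB2OC(C)(C)C(C)(C)O2)OC1(C)C | starting material
23 | di-tert-butyl (2S)-2-{[(1R,2S)-2-(tert-butoxycarbonyl)-1-(2,2-dimethyl-1,3-benzodioxol-5-yl)-6,7-bis(4,4,5,5-tetramethyl-1,3,2-dioxaborolan-2-yl)-1,2-dihydronaphthalene-3-carbonyl]oxy}butanedioate (key-step product) | CC(C)(C)OC(=O)C[C@H](OC(=O)C1=Cc2cc(B3OC(C)(C)C(C)(C)O3)c(B3OC(C)(C)C(C)(C)O3)cc2[C@@H](c2ccc3OC(C)(C)Oc3c2)[C@@H]1C(=O)OC(C)(C)C)C(=O)OC(C)(C)C | intermediate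
24 | di-tert-butyl (2S)-2-{[(1R,2S)-2-(tert-butoxycarbonyl)-1-(2,2-dimethyl-1,3-benzodioxol-5-yl)-6,7-dihydroxy-1,2-dihydronaphthalene-3-carbonyl]oxy}butanedioate | CC(C)(C)OC(=O)C[C@H](OC(=O)C1=Cc2cc(O)c(O)cc2[C@@H](c2ccc3OC(C)(C)Oc3c2)[C@@H]1C(=O)OC(C)(C)C)C(=O)OC(C)(C)C | intermediate
25 | (2S)-2-{[(1R,2S)-2-carboxy-1-(3,4-dihydroxyphenyl)-6,7-dihydroxy-1,2-dihydronaphthalene-3-carbonyl]oxy}butanedioic acid (CNP0323723.1) | O=C(O)C[C@H](OC(=O)C1=Cc2cc(O)c(O)cc2[C@@H](c2ccc(O)c(O)c2)[C@@H]1C(=O)O)C(=O)O | target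

Total step count: 13. Longest linear sequence: 12 steps (steps 1–7 and 9–13; step 8 is the one-step side branch to 19).

Steps most likely to fail

Step 11. What may go wrong: self-coupling of the enediyne at ruthenium (dimerisation or oligomerisation) outruns capture of the ruthenacycle by the hindered diborylalkyne, so that little cross-cyclotrimer forms. Fallback, from 21 back to 25: the two-carbon partner is changed to an alkyne that already carries masked oxygen. Cocyclisation of 21 with di-tert-butoxyethyne under [Rh(cod)2]BF4/BINAP (cationic monovalent rhodium, CH2Cl2, rt) should give di-tert-butyl (2S)-2-{[(1R,2S)-6,7-di-tert-butoxy-2-(tert-butoxycarbonyl)-1-Ar-1,2-dihydronaphthalene-3-carbonyl]oxy}butanedioate F1. Aqueous TFA then removes the two aryl tert-butyl ethers together with the three tert-butyl esters and the acetonide and gives 25 directly, without a boron oxidation.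

Step 5. What may go wrong: poor facial selectivity in the enolate alkylation, the electrophile entering syn to the aryl group and giving the C2 epimer. Fallback, from 6 back to 11: auxiliary control replaces 1,2-induction.
- Hydrolytic decarboxylation of 6 (DMF/H2O, 100 °C) gives (3R)-3-Ar-5-(trimethylsilyl)pent-4-ynoic acid F2.
- Its mixed pivalic anhydride (PivCl, Et3N) is treated with lithiated (4R)-4-benzyl-1,3-oxazolidin-2-one to give (4R)-4-benzyl-3-[(3R)-3-Ar-5-(trimethylsilyl)pent-4-ynoyl]-1,3-oxazolidin-2-one F3.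
- NaN(SiMe3)2 and 9 at −78 °C alkylate the chelated Z-enolate on the face away from the benzyl group to give (4R)-4-benzyl-3-{(2R)-2-[(1R)-1-Ar-3-(trimethylsilyl)prop-2-yn-1-yl]-4-oxo-4-(prop-2-en-1-yloxy)butanoyl}-1,3-oxazolidin-2-one F4.
- LiOH/H2O2 (THF/H2O, 0 °C) removes the auxiliary to give (2R)-2-[(1R)-1-Ar-3-(trimethylsilyl)prop-2-yn-1-yl]-4-oxo-4-(prop-2-en-1-yloxy)butanoic acid F5.
- tert-Butyl 2,2,2-trichloroacetimidate esterifies the acid to 11.

Step 6. What may go wrong: deprotonation at C2 instead of C3, that is loss of site selectivity with epimerisation at C2. Fallback, from 11 back to 17: soft enolisation of an imide fixes the site.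
- Pd(PPh3)4/morpholine frees (3R,4R)-3-(tert-butoxycarbonyl)-4-Ar-6-(trimethylsilyl)hex-5-ynoic acid F6.
- PivCl/Et3N, then 1,3-oxazolidin-2-one and LiCl, give tert-butyl (2R,3R)-3-Ar-2-[2-oxo-2-(2-oxo-1,3-oxazolidin-3-yl)ethyl]-5-(trimethylsilyl)pent-4-ynoate F7.
- Bu2BOTf/iPr2NEt (CH2Cl2, −78 °C) enolises only the imide, and boron aldol addition to 12 gives the β-hydroxy imide F8 (mixture at the two new centres).
- MsCl/Et3N converts it into the methanesulfonate F9, and DBU eliminates to the E enoyl imide 3-{(2E,3S)-4-tert-butoxy-3-[(1R)-1-Ar-3-(trimethylsilyl)prop-2-yn-1-yl]-4-oxo-2-[3-(trimethylsilyl)prop-2-yn-1-ylidene]butanoyl}-1,3-oxazolidin-2-one F10.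
- LiOH/H2O2 cleaves the imide to 17.

Further compounds
F1 | step 11 | di-tert-butyl (2S)-2-{[(1R,2S)-6,7-di-tert-butoxy-2-(tert-butoxycarbonyl)-1-(2,2-dimethyl-1,3-benzodioxol-5-yl)-1,2-dihydronaphthalene-3-carbonyl]oxy}butanedioate | CC(C)(C)OC(=O)C[C@H](OC(=O)C1=Cc2cc(OC(C)(C)C)c(OC(C)(C)C)cc2[C@@H](c2ccc3OC(C)(C)Oc3c2)[C@@H]1C(=O)OC(C)(C)C)C(=O)OC(C)(C)C
F2 | step 5 | (3R)-3-(2,2-dimethyl-1,3-benzodioxol-5-yl)-5-(trimethylsilyl)pent-4-ynoic acid | C[Si](C)(C)C#C[C@@H](c1ccc2OC(C)(C)Oc2c1)CC(=O)O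
F3 | step 5 | (4R)-4-benzyl-3-[(3R)-3-(2,2-dimethyl-1,3-benzodioxol-5-yl)-5-(trimethylsilyl)pent-4-ynoyl]-1,3-oxazolidin-2-one | C[Si](C)(C)C#C[C@@H](c1ccc2OC(C)(C)Oc2c1)CC(=O)N1[C@H](Cc2ccccc2)COC1=O
F4 | step 5 | (4R)-4-benzyl-3-{(2R)-2-[(1R)-1-(2,2-dimethyl-1,3-benzodioxol-5-yl)-3-(trimethylsilyl)prop-2-yn-1-yl]-4-oxo-4-(prop-2-en-1-yloxy)butanoyl}-1,3-oxazolidin-2-one | C[Si](C)(C)C#C[C@@H](c1ccc2OC(C)(C)Oc2c1)[C@H](C(=O)N1[C@H](Cc2ccccc2)COC1=O)CC(=O)OCC=C
F5 | step 5 | (2R)-2-[(1R)-1-(2,2-dimethyl-1,3-benzodioxol-5-yl)-3-(trimethylsilyl)prop-2-yn-1-yl]-4-oxo-4-(prop-2-en-1-yloxy)butanoic acid | C[Si](C)(C)C#C[C@@H](c1ccc2OC(C)(C)Oc2c1)[C@H](C(=O)O)CC(=O)OCC=C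
F6 | step 6 | (3R,4R)-3-(tert-butoxycarbonyl)-4-(2,2-dimethyl-1,3-benzodioxol-5-yl)-6-(trimethylsilyl)hex-5-ynoic acid | C[Si](C)(C)C#C[C@@H](c1ccc2OC(C)(C)Oc2c1)[C@H](C(=O)OC(C)(C)C)CC(=O)O
F7 | step 6 | tert-butyl (2R,3R)-3-(2,2-dimethyl-1,3-benzodioxol-5-yl)-2-[2-oxo-2-(2-oxo-1,3-oxazolidin-3-yl)ethyl]-5-(trimethylsilyl)pent-4-ynoate | C[Si](C)(C)C#C[C@@H](c1ccc2OC(C)(C)Oc2c1)[C@H](C(=O)OC(C)(C)C)CC(=O)N1CCOC1=O
F8 | step 6 | β-hydroxy imide from boron aldol addition of F7 to 12 (mixture at the two new centres) | C[Si](C)(C)C#C[C@@H](c1ccc2OC(C)(C)Oc2c1)[C@H](C(=O)OC(C)(C)C)C(C(=O)N1CCOC1=O)C(O)C#C[Si](C)(C)C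
F9 | step 6 | methanesulfonate of F8 | C[Si](C)(C)C#C[C@@H](c1ccc2OC(C)(C)Oc2c1)[C@H](C(=O)OC(C)(C)C)C(C(=O)N1CCOC1=O)C(OS(C)(=O)=O)C#C[Si](C)(C)C
F10 | step 6 | 3-{(2E,3S)-4-tert-butoxy-3-[(1R)-1-(2,2-dimethyl-1,3-benzodioxol-5-yl)-3-(trimethylsilyl)prop-2-yn-1-yl]-4-oxo-2-[3-(trimethylsilyl)prop-2-yn-1-ylidene]butanoyl}-1,3-oxazolidin-2-one | C[Si](C)(C)C#C[C@@H](c1ccc2OC(C)(C)Oc2c1)[C@H](C(=O)OC(C)(C)C)/C(C(=O)N1CCOC1=O)=C\C#C[Si](C)(C)C
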